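The numbers in the tables are simulated for substances that don't exist, noise included.

Late in Sunday's run X reads 53.1 % at 3.00 min and 55.4 % at 5.00 min, while Z goes from 8.9 % to 12.9 %: the X has gone flat and the Z has not.

| flask | L | J | remark | time |
|---|---|---|---|---|
| Friday's | 0.40 M | 110 mM (held) | the very flask that is asked about, followed so far |  |
| Sunday's | 0.27 M | 110 mM (held) | run made earlier |  |
| flask | 0.40 M | 110 mM (held) |  | 5.0 min |

Friday's run (percent of the L charged)

| time / s | Z / % | X / % |
|---|---|---|
| 10.0 | 0.8 | 9.8 |
| 15.0 | 0.1 | 11.8 |
| 25.0 | 0 | 18.4 |
| 40.0 | 0.7 | 25.4 |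
| 50.0 | 1.2 | 26.9 |
| 80.0 | 2.7 | 33.6 |
| 90.0 | 0.1 | 34.5 |

Sunday's run (percent of the L charged)

| time / min | Z / % | X / % |
|---|---|---|
| 0.250 | 0.5 | 17.5 |
| 0.833 | 2.0 | 40.0 |
| 1.33 | 2.0 | 49.1 |
| 2.00 | 2.5 | 53.1 |
| 3.00 | 8.9 | 53.1 |
| 4.00 | 9.8 | 54.6 |
| 5.00 | 12.9 | 55.4 |

(scatter of a reading: 1 percentage point)

- how much Z there is at 5.0 min, in percent of the L charged
- concentration of X in solution at 80 s, in percent of saturation
- the change that raises the amount of Z at 5.0 min, in percent of the L charged most ("none" if none brings more than 2 percentage points) (larch / cedar / ash / oak / none)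
- amount of Z at 5.0 min, in percent of the L charged, after larch

- given per volume of solution although it is solid: L
- at the start none of L is in solution
- at the start none of J is in solution
- X is what L becomes in solution
- X means what is dissolved; the solid is not counted in it

- larch: doubling the transfer coefficient of J, all else as stated
- cedar: doubling the saturation concentration of J, all else as stated
- ash: doubling the dissolution coefficient of L, all else as stated
- oak: doubling the solubility of L, all else as stated

Step 1, the main step alone: solid L dissolves to X. Sunday's last X and Z readings add up to 68.3 % of the charge, so I take solid to be still present and the flat X to be a concentration that does not depend on the charge. Carried over to Friday's flask, that is 37.4 %. This number is Sunday's late X concentration divided by a flask's own charge, the ceiling share. Friday's X reading at 80.0 s is 89.9 % of it.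

Step 2, adding X with dissolved J to give Z. This step drains X while dissolving refills it, so I expect the ceiling to sit under true saturation and treat that percentage of the ceiling as a high figure for saturation. Both flasks hold J at 110 mM, so I take Z in molar terms to be the same in both. Sunday's last reading then gives 8.71 % of Friday's charge, and I commit to that.

Step 3, the rest: J starts with none in solution. With X flat, the Z step is pseudo-first-order in dissolved J. Sunday's Z gain per minute is about 4.67 times greater late than early, a rough reading given the scatter of 1 percentage point. I read that as J arriving, and I take that arrival to be the same in both flasks, so my figure for Z stands.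

The forecast says 8.7 %, 90 %, cedar and 10 %: “Doubling saturated J doubles Z in either regime”.

    X + E → Z (k = 0.0489 M⁻¹ s⁻¹)
    2 E → G (k = 0.0630 M⁻¹ s⁻¹)
    X + Z → D (k = 0.0257 M⁻¹ s⁻¹)
    L ⇌ X, rate k4*(cs4 - [X]) while solid is left; crystals form when [X] > cs4 (solubility = 0.160 M, k = 0.0233 s⁻¹)
    J ⇌ E, rate k5*(csat - [E]) (kL = 0.00488 s⁻¹)

The flask gives 9.20 % of Z, with cedar as the best change and 13.4 % of Z after larch. Its X stands at 81.8 % of saturation at 80 s. At 5.00 min X stands at 36.2 %, near its ceiling share of 37.4 %, yet that is 90.5 % of saturation, and saturation is where flask and forecast part. With 1.6 M of L the ceiling share is 9.35 %, and that flask's X stands at 9.05 %. At 0.823 min in Friday's flask, X goes to Z 18 times as fast as to D. By 5.00 min that ratio has dropped to 1.7.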